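The numbers in the tables come from a simulation from invented constants.

How much ring can the flask charged with 10 mM of solid substrate show within 30 h, and when? I had to answer that from two earlier runs.

| flask | solid substrate | remark | time |
|---|---|---|---|
| Tuesday's | 5 mM | run made earlier |  |
| Monday's | 20 mM | run made earlier |  |
| flask | 10 mM |  | 30 h |

| run | time / h | ring / % |
|---|---|---|
| Tuesday's | 1.50 | 44.0 |
| Tuesday's | 2.50 | 62.4 |
| Tuesday's | 4.00 | 58.1 |
| Tuesday's | 6.00 | 49.6 |
| Tuesday's | 12.0 | 36.9 |
| Tuesday's | 20.0 | 25.8 |
| Tuesday's | 30.0 | 17.7 |
| Monday's | 1.50 | 10.0 |
| Monday's | 2.50 | 14.8 |
| Monday's | 4.00 | 21.0 |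
| Monday's | 6.00 | 25.8 |
| Monday's | 12.0 | 24.2 |
| Monday's | 20.0 | 14.4 |
| Monday's | 30.0 | 5.8 |

(standard deviation of a reading: 1 percentage point)

- the moment within 30 h at which there is most ring
- the amount of ring, in percent of the solid substrate charged, at that time

- solid, in amounts per volume of the solution: solid substrate
- at the start none of the solid substrate is in solution

My bench rule was that ring peaks when the last solid has dissolved. As the zero of the scale I took the case in which the charge makes no difference to the early millimolar amount. At 1.50 h Tuesday's run held 2.20 mM of ring and Monday's 2.00 mM, though Monday's charge was 4.00 times Tuesday's, so I read this as dissolving that is zero order in the charge. I named the feed, the millimolar ring made per hour while solid lasts, and took it from Tuesday's first reading as 1.47 mM/h. The charge over the feed gives a clearing time. For Tuesday's run that is 3.41 h, between its highest reading at 2.50 h and the next at 4.00 h, so the rule held there. For Monday's run it is 13.6 h, later than its reading at 12.0 h, but its two top readings, at 6.00 h and 12.0 h, differ by 1.6 percentage points against a scatter of 1 point per reading, so I could place that peak only roughly and the readings neither confirmed nor refuted the rule there. The border showed in the feed itself: at 6.00 h Monday's run held 5.16 mM of ring, 0.586 times what the feed gives over that time, so in Monday's run a steady feed of ring had stopped holding by then. The flask's clearing time, 6.82 h, lay later than that reading, so I took it as a rough figure. I committed to a peak near 6.82 h, holding Monday's 6.00 h amount, 51.6 % of this charge.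

The forecast's words were: “Formation is therefore roughly zero order, limited by dissolving solid”. It gave 44 % at 4.7 h, earlier than my time.

The flask gave 48.3 % at 6.11 h, 1.30 times the forecast's time, and its solid substrate stood at 0 % at 6.11 h. My clearing time from the feed lay 0.710 h later than that peak.

    starting material ⇌ ring (K = 2.40, k = 0.00103 /s)
    2 starting material → open dimer (k = 0.0241 /M/s)
    starting material + open dimer → open trimer (k = 0.0259 /M/s)
    solid substrate ⇌ starting material, rate k4*(cs4 - [starting material]) while solid is left; crystals form when [starting material] > cs4 (solubility = 3.30 mM, k = 2.59 × 10⁻⁴ /s)

For a reading of the same flask at 8.0 h, the feed put clearing at 6.82 h, earlier than that reading, so the peak should fall inside the window. Computed, the highest amount up to then was 48.3 %, and ring at the reading had fallen to 39.9 %.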